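**Assumption:** The target SMILES has no stereocentre and no stereogenic double bond. Gentiside K is therefore achiral, and "single enantiomer" requires no action.

## Retrosynthetic overview
1. Gentiside K is the ester of 2,3-dihydroxybenzoic acid with the unbranched C24 alcohol, so the ester linkage is the only strategic bond.
2. Disconnect the O–CH2 bond in the Mitsunobu sense. Acid 1 serves as the carboxylate nucleophile, and 1-tetracosanol 2 becomes the electrophile once activated in the flask.
3. No ring is formed, because the one benzene ring is bought with 1. No protecting groups are used and there is no stereocentre to set.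

## Route

Step 1
Reactants: 1 2,3-dihydroxybenzoic acid; 2 1-tetracosanol
Product: 4 tetracosyl 2,3-dihydroxybenzoate (gentiside K), via alkoxyphosphonium carboxylate 3 (not isolated)
Conditions: PPh3 (1.2 equiv), DIAD (1.2 equiv, dropwise), THF, N2, 0 °C → rt, 12 h
Reagents that add atoms: none
Why: In this Mitsunobu esterification only the carboxylic acid (pKa about 3, against about 10 for the phenols) protonates the PPh3/DIAD adduct, the primary alcohol is activated as alkoxyphosphonium salt 3, and the carboxylate displaces triphenylphosphine oxide by SN2 at the unhindered CH2, so the free catechol needs no protection and no stereocentre is involved.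

## Compound list
1 | 2,3-dihydroxybenzoic acid | OC(=O)c1cccc(O)c1O | starting material
2 | 1-tetracosanol (lignoceryl alcohol, unbranched C24) | CCCCCCCCCCCCCCCCCCCCCCCCO | starting material
3 | tetracosyloxy(triphenyl)phosphonium 2,3-dihydroxybenzoate (ion pair) | CCCCCCCCCCCCCCCCCCCCCCCCO[P+](c1ccccc1)(c1ccccc1)c1ccccc1.[O-]C(=O)c1cccc(O)c1O | intermediate
4 | tetracosyl 2,3-dihydroxybenzoate (gentiside K) | CCCCCCCCCCCCCCCCCCCCCCCCOC(=O)c1cccc(O)c1O | target

Total step count: 1
Longest linear sequence: 1

## Steps most likely to fail
The route has only one step, so only step 1 can be ranked.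

**Step 1, risks:**
- The free catechol may engage the PPh3/DIAD system, giving a cyclic aryloxyphosphorane or an aryl ether.
- Alcohol 2 is poorly soluble in cold THF.
- The waxy product may be hard to free from the phosphorus and hydrazine residues.

**Step 1, fallback:** The fallback switches from alkyl–O to acyl–O bond formation on a protected catechol. It sets out from 1 and comes back to the route at 4, using 2 on the way.

Acid 1 is perbenzylated (BnBr, K2CO3, DMF, 60 °C) to benzyl 2,3-bis(benzyloxy)benzoate F1. The benzyl ester alone is saponified (NaOH, THF/MeOH/H2O, reflux, then HCl) to 2,3-bis(benzyloxy)benzoic acid F2. This acid is coupled with 2 in a Steglich-type esterification (EDC·HCl, DMAP, CH2Cl2, 35 °C) to tetracosyl 2,3-bis(benzyloxy)benzoate F3. Hydrogenolysis of the two benzyl ethers (H2 1 atm, 10 % Pd/C, EtOAc/THF, rt) leaves the non-benzylic tetracosyl ester untouched and gives 4.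

## Further compounds
F1 | step 1 | benzyl 2,3-bis(benzyloxy)benzoate | O=C(OCc1ccccc1)c1cccc(OCc2ccccc2)c1OCc1ccccc1
F2 | step 1 | 2,3-bis(benzyloxy)benzoic acid | OC(=O)c1cccc(OCc2ccccc2)c1OCc1ccccc1
F3 | step 1 | tetracosyl 2,3-bis(benzyloxy)benzoate | CCCCCCCCCCCCCCCCCCCCCCCCOC(=O)c1cccc(OCc2ccccc2)c1OCc1ccccc1
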